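(Readings and results are calculated on assumed constants; the scatter is artificial.)

**Two charges.** The reagent charges stand in the ratio 0.656, Sunday's to Saturday's, with solid substrate and protic impurity charged alike, and the flask asked about is Sunday's run carried on to 4.0 d.

| flask | solid substrate | reagent | protic impurity | remark | time |
|---|---|---|---|---|---|
| Sunday's | 0.041 M | 0.164 M | 2.05 mM | the very flask that is asked about, followed so far |  |
| Saturday's | 0.041 M | 0.25 M | 2.05 mM | run made earlier |  |
| flask | 0.041 M | 0.164 M | 2.05 mM |  | 4.0 d |

Sunday's run (percent of the solid substrate charged)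

| time / h | target / % | dissolved substrate / % | solid substrate / % |
|---|---|---|---|
| 1.00 | 0 | 19.4 | 79.0 |
| 3.00 | 0 | 30.5 | 67.3 |
| 5.00 | 1.4 | 29.8 | 64.2 |
| 8.00 | 8.7 | 30.6 | 59.4 |
| 12.0 | 13.4 | 29.9 | 53.3 |
| 15.0 | 13.7 | 31.0 | 53.2 |
| 20.0 | 16.5 | 32.5 | 49.9 |

Saturday's run (percent of the solid substrate charged)

| time / d | target / % | dissolved substrate / % | solid substrate / % |
|---|---|---|---|
| 0.625 | 19.3 | 30.3 | 46.6 |
| 1.25 | 30.2 | 29.7 | 33.1 |
| 1.67 | 35.7 | 29.8 | 29.0 |
| 2.50 | 40.9 | 31.5 | 23.0 |
| 3.00 | 41.9 | 32.9 | 20.0 |
| 4.00 | 46.1 | 32.1 | 17.1 |

(readings scatter by 1 percentage point)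

- as a solid, counted per litre of solution: solid substrate
- steps thought possible: reagent -> side product; solid substrate <-> dissolved substrate; 2 reagent -> self-condensation product; dissolved substrate + reagent -> target; solid substrate + protic impurity -> quenched substrate
- at the start none of the solid substrate is in solution
- dissolved substrate means what is dissolved; the solid is not counted in it

* amount of target at 4.0 d, in percent of the solid substrate charged
* concentration of dissolved substrate in solution at 4.0 d, in percent of saturation

**The reach.** Dissolved substrate reads level on Saturday, between 29.7 % and 32.9 %, while solid remains, so we treat target formation as pseudo-first-order in reagent, and target made then follows the reagent's fraction left, summed over time. We call the reach the target made, as a fraction of the solid substrate charged, per molar of reagent charged; Saturday's at 4.00 d is 1.84 M⁻¹, which on Sunday's charge gives 30.2 %.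

**Weak link.** That step assumes both flasks keep the same fraction of reagent, which holds for a first-order loss, but the self-condensation of two reagent, where it runs, lets a leaner charge keep a larger fraction. Sunday's 15.0 h is Saturday's 0.625 d, and the target readings there, 13.7 % and 19.3 %, make Sunday's reach at that moment 1.08 times Saturday's, a reading that carries their scatter. Assuming that factor holds on to 4.0 d, we commit to 32.7 % of target. Taking dissolved and quenched substrate as on Saturday, we reckon the solid left in this flask as Saturday's plus the target not made, 30.5 %, more than the 17.1 % beside which Saturday's solution still read 32.1 %, so we expect this flask's solution to stay close to saturation.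

**The result.** The forecast, 37 % of target and 99 % of saturation, stands above our target figure, holding that “Sunday's points favour second-order”. The flask gives 32.9 % of target and 99.8 % of saturation.

    reagent → side product (k = 7.23 × 10⁻⁶ s⁻¹)
    solid substrate ⇌ dissolved substrate, rate k2*(cs2 - [dissolved substrate]) while solid is left; crystals form when [dissolved substrate] > cs2 (solubility = 13.0 mM, k = 2.72 × 10⁻⁴ s⁻¹)
    2 reagent → self-condensation product (k = 1.50 × 10⁻⁵ M⁻¹ s⁻¹)
    dissolved substrate + reagent → target (k = 7.33 × 10⁻⁵ M⁻¹ s⁻¹)
    solid substrate + protic impurity → quenched substrate (k = 9.19 × 10⁻⁴ M⁻¹ s⁻¹)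

This flask's reagent is down to 3.8 % of its own charge at 4.0 d, and its reach is 2.01 M⁻¹, above the 1.84 M⁻¹ read on Saturday.

**A neighbour.** For a neighbour flask with 0.28 M of reagent, its other charges and the time as in this flask, Saturday's reach gives 51.5 % of target; the computed neighbour holds 48.8 %, a reach of 1.74 M⁻¹, below the one read on Saturday.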